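**Plan**
- Cuts, in retrosynthetic order: the two acetate C–O bonds and the silyl ether; C9–C11 (sp2–sp3 Suzuki–Miyaura coupling); C3–C4 (ring A); C10–C1 and C10–CH3 (two enolate alkylations). This leads back to (R)-carvone, iodomethane, 1,3-diiodopropane and (2E)-3-methylpent-2-en-4-yn-1-ol.
- Forward: ring B is the carvone ring. C10 is dialkylated, ring A is closed by the C3–C4 bond (step 4), ring B is oxidised to the 6,9-ene-dione, reductive triflation at C9 lets the C11–C16 chain be joined, and the C7 and C6 oxygens are set last.
- Enabling feature: C4 of ring A is a quaternary carbon with two methyl groups, bonded to the ring-fusion carbon C5. It is therefore the Markovnikov carbon of the isopropenyl group that carvone already carries at C5. C3 is a plain CH2 three carbons out from the angular C10, and ring A has no heteroatom, so joining a tertiary C4 radical to a primary C3 iodide leaves nothing to remove.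
- Stereochemistry: C5 is bought with (R)-carvone. C10 is set by alkylation anti to the isopropenyl group. C7 is set by enolate hydroxylation anti to the angular methyl. C6 is set by hydride delivery to the α face. 13E comes from the starting enynol.
- Helper: the enone is masked as an allylic alcohol for the key step (step 3), and the oxidation level is restored in step 5.

Key step: step 4

Remark on the chemistry: labdane numbering (ring carbons C1–C10, chain C11–C16) is used throughout. Compounds 3, 6 and 7 are drawn as the expected major epimers; the minor epimer of 3 converges at 5, and that of 6 and 7 converges at 9. The (2E)-enynol 12 is taken as a commercial material.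

Step 1
Reactants: 1 (R)-(−)-carvone
Product: 3 (5R,6S)-2,6-dimethyl-5-(prop-1-en-2-yl)cyclohex-2-en-1-one (trans-6-methylcarvone), via lithium dienolate 2 (not isolated)
Conditions: LiN(i-Pr)2, THF, −78 °C; MeI, −78 → 0 °C
Reagents that add atoms: iodomethane, CI
Why: Kinetic deprotonation at the only enolisable α′ carbon (C10) gives the cross-conjugated dienolate, and its SN2 methylation (enolate alkylation) should give mainly the trans product; this centre is re-set in step 2, so its ratio does not matter.

Step 2
Reactants: 3 trans-6-methylcarvone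
Product: 5 (5S,6S)-6-(3-iodopropyl)-2,6-dimethyl-5-(prop-1-en-2-yl)cyclohex-2-en-1-one, via lithium enolate 4 (not isolated)
Conditions: LiN(i-Pr)2, THF, −78 → −20 °C; DMPU, I(CH2)3I (5 equiv), −78 °C → rt
Reagents that add atoms: 1,3-diiodopropane, ICCCI
Why: Enolate alkylation in which the planar tetrasubstituted enolate should be attacked anti to the neighbouring C5 isopropenyl group, so the C1–C3 chain ends trans to the isopropenyl and the methyl cis to it, which is the C10 configuration of the target; excess diiodide suppresses double alkylation.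

Step 3
Reactants: 5 iodopropyl enone
Product: 6 (1S,5S,6S)-6-(3-iodopropyl)-2,6-dimethyl-5-(prop-1-en-2-yl)cyclohex-2-en-1-ol
Conditions: NaBH4, CeCl3·7H2O, MeOH, −40 → 0 °C
Reagents that add atoms: none
Why: Luche 1,2-reduction (hydride expected anti to the axial C10 methyl) masks the enone as an allylic alcohol, because a conjugated enone would itself accept the hydrogen atom from the manganese hydride in step 4; the carbinol centre is temporary and is oxidised away in step 5.

Step 4
Reactants: 6 iodo allylic alcohol
Product: 7 (1S,4aS,8aS)-2,5,5,8a-tetramethyl-1,4,4a,5,6,7,8,8a-octahydronaphthalen-1-ol (trans-fused)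
Conditions: Mn(dpm)3 (cat., dpm = dipivaloylmethanate), Ni(acac)2 (cat.), PhSiH3, K2CO3, (CF3)2CHOH, ClCH2CH2Cl (0.02 M), rt, argon
Reagents that add atoms: none
Why: Proposed new method: a manganese hydride formed from Mn(dpm)3 and PhSiH3 transfers a hydrogen atom to the terminal CH2 of the isopropenyl group (Markovnikov MHAT) to give the tertiary C4 radical, while low-valent nickel activates the primary C3–I bond; capture of the radical by the alkylnickel gives a seven-membered dialkyl metallacycle of trivalent nickel, whose reductive elimination forms the C3–C4 bond and the quaternary gem-dimethyl carbon. The closest known reaction type is the intermolecular manganese/nickel dual-catalysed Markovnikov hydroalkylation of unactivated 1,1-disubstituted alkenes with primary alkyl iodides to give quaternary carbons; only the ring-closing version is new. Ring A closes as a six-membered ring by intramolecular sp3–sp3 coupling, formally a 6-exo-tet substitution at C3 by the C4 radical. No stereocentre is created, since C4 carries two methyl groups; the trans ring fusion is inherited from 6, where the iodopropyl chain on C10 and the isopropenyl on C5 are trans, and C5 and C10 are not touched. The step needs hydrogen-atom transfer to the 1,1-disubstituted alkene in preference to the trisubstituted ring alkene, which the steric preference of MHAT for an unhindered terminal CH2 and the prior removal of the enone (step 3) should secure; it also needs ring closure to outrun plain hydrogenation or hydrodeiodination, which the 1,6-proximity of C3 and C4 and moderate dilution favour.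

Step 5
Reactants: 7 bicyclic allylic alcohol
Product: 9 (4aS,8aS)-2,5,5,8a-tetramethyl-4a,5,6,7,8,8a-hexahydronaphthalene-1,4-dione, via enone 8 (not isolated)
Conditions: MnO2, CH2Cl2, rt; filter; then Pd(OH)2/C (cat.), t-BuOOH, K2CO3, CH2Cl2, 4 °C → rt
Reagents that add atoms: tert-butyl hydroperoxide, CC(C)(C)OO
Why: Allylic alcohol oxidation returns the enone, and palladium-mediated tert-butylperoxyl allylic oxidation should then convert its only γ-methylene (C6) into a ketone (enone to ene-1,4-dione oxidation); C5 becomes α to a carbonyl, but the trans fusion is the thermodynamic one.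

Step 6
Reactants: 9 ene-dione
Product: 11 (4aS,8aS)-2,5,5,8a-tetramethyl-4-oxo-3,4,4a,5,6,7,8,8a-octahydronaphthalen-1-yl trifluoromethanesulfonate, via lithium enolate 10 (not isolated)
Conditions: LiBH(s-Bu)3 (1.0 equiv), THF, −78 °C; then N-(5-chloropyridin-2-yl)-N-(trifluoromethylsulfonyl)triflamide, −78 → 0 °C
Reagents that add atoms: N-(5-chloropyridin-2-yl)bis(trifluoromethanesulfonyl)imide, FC(F)(F)S(=O)(=O)N(c1ccc(Cl)cn1)S(=O)(=O)C(F)(F)F
Why: Conjugate hydride reduction by the bulky borohydride at the unsubstituted alkene carbon C7 should give the C9 enolate regiospecifically (C10 is quaternary), which is O-sulfonylated in situ to the tetrasubstituted enol triflate (reductive enolate trapping), leaving the C6 ketone free.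

Step 7
Reactants: 12 (2E)-3-methylpent-2-en-4-yn-1-ol
Product: 13 tert-butyldimethyl{[(2E)-3-methylpent-2-en-4-yn-1-yl]oxy}silane
Conditions: t-BuMe2SiCl, imidazole, DMF, 0 °C → rt
Reagents that add atoms: tert-butyldimethylsilyl chloride, CC(C)(C)[Si](C)(C)Cl
Why: Standard silyl ether formation on a primary allylic alcohol, giving a group that survives steps 8–12 and is removed without touching acetates.

Step 8
Reactants: 13 silyl enyne
Product: 14 tert-butyldimethyl{[(2E)-3-methylpenta-2,4-dien-1-yl]oxy}silane
Conditions: H2 (1 atm), Pd/CaCO3 poisoned with Pb(OAc)2, quinoline, hexane/EtOAc, rt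
Reagents that add atoms: none
Why: Poisoned-palladium semihydrogenation of the terminal alkyne to the vinyl group, leaving the E trisubstituted alkene unchanged.

Step 9
Reactants: 11 enol triflate; 14 silyl diene
Product: 16 15-(tert-butyldimethylsilyloxy)labda-8,13E-dien-6-one (5α-H, 10β-CH3), via B-alkyl-9-BBN 15 (not isolated)
Conditions: 14, 9-BBN-H, THF, 0 °C → rt; then 11, Pd(dppf)Cl2 (cat.), AsPh3, Cs2CO3, DMF/THF/H2O, rt
Reagents that add atoms: none
Why: B-alkyl Suzuki–Miyaura coupling in which 9-BBN should add anti-Markovnikov to the monosubstituted diene terminus only, and the primary alkylborane then couples with the 2,6,6-trisubstituted cyclohexenyl triflate (a triflate class known to couple), forming C9–C11 with the 13E alkene carried over unchanged.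

Step 10
Reactants: 16 labda-8,13-dien-6-one
Product: 18 15-(tert-butyldimethylsilyloxy)-7α-hydroxylabda-8,13E-dien-6-one, via potassium dienolate 17 (not isolated)
Conditions: KN(SiMe3)2, THF, −78 °C; 2-(phenylsulfonyl)-3-phenyloxaziridine, −78 °C; AcOH quench at −78 °C
Reagents that add atoms: 2-(phenylsulfonyl)-3-phenyloxaziridine, O=S(=O)(c1ccccc1)N1OC1c1ccccc1
Why: Deprotonation at the doubly activated C7 gives the extended dienolate, and oxaziridine hydroxylation of the enolate should occur at its α carbon C7 (C9 is fully substituted) from the α face, anti to the axial C10 methyl and the 4β methyl, which places the hydroxyl pseudo-axial where it also avoids A(1,2) strain with the C8 methyl.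

Step 11
Reactants: 18 α-hydroxy ketone
Product: 19 15-(tert-butyldimethylsilyloxy)labda-8,13E-diene-6β,7α-diol
Conditions: Me4NBH(OAc)3, MeCN/AcOH, −20 °C → rt
Reagents that add atoms: none
Why: Evans–Saksena hydroxyl-directed reduction, in which the boron bound to the 7α oxygen delivers hydride to the α face of C6, the same face open to external hydride because the β face is blocked by the syn-axial 4β and C10 methyls, giving the axial 6β alcohol trans to the 7α hydroxyl; the acidic medium avoids α-ketol shift.

Step 12
Reactants: 19 diol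
Product: 20 6β,7α-diacetoxy-15-(tert-butyldimethylsilyloxy)labda-8,13E-diene
Conditions: Ac2O, DMAP, pyridine, 50 °C
Reagents that add atoms: acetic anhydride, CC(=O)OC(C)=O
Why: DMAP-catalysed acylation with retention at both carbinol centres, with warming to drive esterification of the hindered axial 6β hydroxyl.

Step 13
Reactants: 20 diacetate silyl ether
Product: 21 6β,7α-diacetoxylabda-8,13E-dien-15-ol (target, 5S,6S,7S,10S)
Conditions: HF·pyridine, pyridine, THF, 0 °C → rt
Reagents that add atoms: none
Why: Buffered fluoride cleavage of the primary allylic silyl ether, under which secondary acetates neither cleave nor migrate.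

**Compound list**
1 | (R)-(−)-carvone, (5R)-2-methyl-5-(prop-1-en-2-yl)cyclohex-2-en-1-one | CC1=CC[C@H](CC1=O)C(C)=C | starting material
2 | lithium dienolate of 1 (O–C9=C10) | C1C=C(C)C(O[Li])=C[C@@H]1C(C)=C | intermediate
3 | (5R,6S)-2,6-dimethyl-5-(prop-1-en-2-yl)cyclohex-2-en-1-one | C1C=C(C)C(=O)[C@@H](C)[C@@H]1C(C)=C | intermediate
4 | lithium enolate of 3 (O–C9=C10) | C1C=C(C)C(O[Li])=C(C)[C@@H]1C(C)=C | intermediate
5 | (5S,6S)-6-(3-iodopropyl)-2,6-dimethyl-5-(prop-1-en-2-yl)cyclohex-2-en-1-one | C1C=C(C)C(=O)[C@@](C)(CCCI)[C@@H]1C(C)=C | intermediate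
6 | (1S,5S,6S)-6-(3-iodopropyl)-2,6-dimethyl-5-(prop-1-en-2-yl)cyclohex-2-en-1-ol | C1C=C(C)[C@H](O)[C@@](C)(CCCI)[C@@H]1C(C)=C | intermediate
7 | (1S,4aS,8aS)-2,5,5,8a-tetramethyl-1,4,4a,5,6,7,8,8a-octahydronaphthalen-1-ol | C1C=C(C)[C@H](O)[C@@]2(C)CCCC(C)(C)[C@H]12 | intermediate
8 | (4aS,8aS)-2,5,5,8a-tetramethyl-4a,5,6,7,8,8a-hexahydronaphthalen-1(4H)-one | C1C=C(C)C(=O)[C@@]2(C)CCCC(C)(C)[C@H]12 | intermediate
9 | (4aS,8aS)-2,5,5,8a-tetramethyl-4a,5,6,7,8,8a-hexahydronaphthalene-1,4-dione | O=C1C=C(C)C(=O)[C@@]2(C)CCCC(C)(C)[C@H]12 | intermediate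
10 | lithium (4aS,8aS)-2,5,5,8a-tetramethyl-4-oxo-3,4,4a,5,6,7,8,8a-octahydronaphthalen-1-olate | O=C1CC(C)=C(O[Li])[C@@]2(C)CCCC(C)(C)[C@H]12 | intermediate
11 | (4aS,8aS)-2,5,5,8a-tetramethyl-4-oxo-3,4,4a,5,6,7,8,8a-octahydronaphthalen-1-yl trifluoromethanesulfonate | O=C1CC(C)=C(OS(=O)(=O)C(F)(F)F)[C@@]2(C)CCCC(C)(C)[C@H]12 | intermediate
12 | (2E)-3-methylpent-2-en-4-yn-1-ol | C#C/C(C)=C/CO | starting material
13 | tert-butyldimethyl{[(2E)-3-methylpent-2-en-4-yn-1-yl]oxy}silane | C#C/C(C)=C/CO[Si](C)(C)C(C)(C)C | intermediate
14 | tert-butyldimethyl{[(2E)-3-methylpenta-2,4-dien-1-yl]oxy}silane | C=C/C(C)=C/CO[Si](C)(C)C(C)(C)C | intermediate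
15 | 9-[(3E)-5-(tert-butyldimethylsilyloxy)-3-methylpent-3-en-1-yl]-9-borabicyclo[3.3.1]nonane | CC(C)(C)[Si](C)(C)OC/C=C(\C)CCB1C2CCCC1CCC2 | intermediate
16 | 15-(tert-butyldimethylsilyloxy)labda-8,13E-dien-6-one | O=C1CC(C)=C(CC/C(C)=C/CO[Si](C)(C)C(C)(C)C)[C@@]2(C)CCCC(C)(C)[C@H]12 | intermediate
17 | potassium dienolate of 16 (O–C6=C7–C8=C9) | [K]OC1=CC(C)=C(CC/C(C)=C/CO[Si](C)(C)C(C)(C)C)[C@@]2(C)CCCC(C)(C)[C@H]12 | intermediate
18 | 15-(tert-butyldimethylsilyloxy)-7α-hydroxylabda-8,13E-dien-6-one | O=C1[C@@H](O)C(C)=C(CC/C(C)=C/CO[Si](C)(C)C(C)(C)C)[C@@]2(C)CCCC(C)(C)[C@H]12 | intermediate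
19 | 15-(tert-butyldimethylsilyloxy)labda-8,13E-diene-6β,7α-diol | O[C@@H]1[C@@H](O)C(C)=C(CC/C(C)=C/CO[Si](C)(C)C(C)(C)C)[C@@]2(C)CCCC(C)(C)[C@H]12 | intermediate
20 | 6β,7α-diacetoxy-15-(tert-butyldimethylsilyloxy)labda-8,13E-diene | CC(=O)O[C@@H]1[C@@H](OC(C)=O)C(C)=C(CC/C(C)=C/CO[Si](C)(C)C(C)(C)C)[C@@]2(C)CCCC(C)(C)[C@H]12 | intermediate
21 | 6β,7α-diacetoxylabda-8,13E-dien-15-ol (CNP0187815.1) | CC(=O)O[C@@H]1[C@@H](OC(C)=O)C(C)=C(CC/C(C)=C/CO)[C@@]2(C)CCCC(C)(C)[C@H]12 | target

Total step count: 13. Longest linear sequence: 11 steps (steps 1–6 and 9–13); the side-chain branch is steps 7–8.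

**Steps most likely to fail**

Step 4 (proposed new method). The tertiary radical may be reduced to an isopropyl group, or the iodide hydrodehalogenated, before the nickel-mediated C–C bond forms. Hydrogen-atom transfer to the ring alkene and intramolecular O-alkylation of the free alcohol by the iodide are further risks. The fallback uses a known MHAT radical conjugate addition with a removable acceptor. It sets out from 3: the enolate of 3 is alkylated with 3-bromo-2-(phenylsulfonyl)prop-1-ene to give (5S,6S)-2,6-dimethyl-6-[2-(phenylsulfonyl)prop-2-en-1-yl]-5-(prop-1-en-2-yl)cyclohex-2-en-1-one F1. Luche reduction gives the corresponding cyclohex-2-en-1-ol F2. Fe(acac)3 and PhSiH3 in EtOH should then generate the same C4 radical, which adds 6-endo to the terminal CH2 (future C3) of the vinyl sulfone in a Giese reaction, giving the bicyclic 7-(phenylsulfonyl)octahydronaphthalen-1-ol F3. Reductive desulfonylation with sodium amalgam (Na/Hg, Na2HPO4, MeOH) returns to the route at 7.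

Step 6. Hydride may be delivered to C8 or to the C6 carbonyl instead of C7, and the C9 enolate may exchange a proton with the acidic C7 methylene of product already formed before it is sulfonylated, scrambling the enolate position. The fallback separates reduction from sulfonylation under non-basic conditions. It sets out from 9: RhCl(PPh3)3-catalysed 1,4-hydrosilylation with Et3SiH should give the isolable (4aS,8aS)-2,5,5,8a-tetramethyl-1-(triethylsilyloxy)-4a,5,6,7,8,8a-hexahydronaphthalen-4(3H)-one F4. Treatment of F4 with CsF and N-phenylbis(trifluoromethanesulfonimide) in DME converts the silyl enol ether directly into the enol triflate and returns to the route at 11.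

Step 10. The potassium alkoxide of the product may undergo α-ketol transposition into conjugation with the C8–C9 alkene, deprotonation may compete at C5, and facial selectivity at C7 may be insufficient with the bulky oxaziridine. The fallback replaces enolate oxidation by a Rubottom oxidation of a neutral silyl dienol ether. It sets out from 16: soft enolisation (Me3SiOTf, Et3N, CH2Cl2, 0 °C) should give 15-(tert-butyldimethylsilyloxy)-6-(trimethylsilyloxy)labda-6,8,13E-triene F5. Epoxidation of the electron-rich C6–C7 enol ether with one equivalent of dimethyldioxirane at −78 °C from the α face, followed by mild acidic desilylation, returns to the route at 18.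

**Further compounds**
F1 | step 4 | (5S,6S)-2,6-dimethyl-6-[2-(phenylsulfonyl)prop-2-en-1-yl]-5-(prop-1-en-2-yl)cyclohex-2-en-1-one | C1C=C(C)C(=O)[C@@](C)(CC(=C)S(=O)(=O)c2ccccc2)[C@@H]1C(C)=C
F2 | step 4 | (1S,5S,6S)-2,6-dimethyl-6-[2-(phenylsulfonyl)prop-2-en-1-yl]-5-(prop-1-en-2-yl)cyclohex-2-en-1-ol | C1C=C(C)[C@H](O)[C@@](C)(CC(=C)S(=O)(=O)c2ccccc2)[C@@H]1C(C)=C
F3 | step 4 | (1S,4aS,8aS)-2,5,5,8a-tetramethyl-7-(phenylsulfonyl)-1,4,4a,5,6,7,8,8a-octahydronaphthalen-1-ol (sulfone epimers) | C1C=C(C)[C@H](O)[C@@]2(C)CC(S(=O)(=O)c3ccccc3)CC(C)(C)[C@H]12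
F4 | step 6 | (4aS,8aS)-2,5,5,8a-tetramethyl-1-(triethylsilyloxy)-4a,5,6,7,8,8a-hexahydronaphthalen-4(3H)-one | O=C1CC(C)=C(O[Si](CC)(CC)CC)[C@@]2(C)CCCC(C)(C)[C@H]12
F5 | step 10 | 15-(tert-butyldimethylsilyloxy)-6-(trimethylsilyloxy)labda-6,8,13E-triene | C[Si](C)(C)OC1=CC(C)=C(CC/C(C)=C/CO[Si](C)(C)C(C)(C)C)[C@@]2(C)CCCC(C)(C)[C@H]12
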